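If the balance is written for L, the species charged in the smaller amount (0.30 M against 0.450 M of Q and 0.750 M of D, which makes it the limiting reagent), two losses stand in it: L pairs with itself to L2, and L leaks through G, which Q and D trap as Q.G and D.G.

| flask | L | Q | D | temperature | time | remark |
|---|---|---|---|---|---|---|
| birch | 0.30 M | 0.450 M (in portions, 2, over 40 min) | 0.750 M | 0 °C | 50 min | first portion at the start, last at 40 min |
| ash | 0.30 M (fed, over 40 min) | 0.450 M | 0.750 M | 0 °C | 50 min | all else is in the flask from the start; the feed brings no volume worth counting |
| oak | 0.30 M | 0.450 M (fed, over 40 min) | 0.750 M |  | 50 min | the addition at −40 °C, then warmed to 0 °C; the feed brings no volume worth counting |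
| elm | 0.30 M | 0.450 M | 0.750 M | 0 °C | 50 min | everything together at the start |
| maple | 0.30 M | 0.450 M | 0.750 M |  | 50 min | everything together at the start at −40 °C, warmed to 0 °C at 40 min |

    L ⇌ G (K1 = 0.069, k1 = 0.0232 min⁻¹, Ea1 = 74.0 kJ mol⁻¹, ΔH1 = −21.0 kJ mol⁻¹)
    Q + G → Q.G (k2 = 0.478 L mol⁻¹ min⁻¹, Ea2 = 59.0 kJ mol⁻¹)
    D + G → D.G (k3 = 0.187 L mol⁻¹ min⁻¹, Ea3 = 51.0 kJ mol⁻¹)
    2 L → L2 (k4 = 0.141 L mol⁻¹ min⁻¹, Ea4 = 69.0 kJ mol⁻¹)
    (constants at 0 °C)

- percent here means L units held: one L2 counts as two
- two of one species on the left: rate k times its square, two consumed each time
- the constants hold at 0 °C; other temperatures follow from the activation energies and enthalpies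

- the flask that comes out highest in amount of L2, in percent of the L charged; "all alike" if 1.5 percentage points covers them all (birch / ash / oak / elm / maple / all alike)
- amount of L2 at the end, in percent of the L charged, birch
- amount of L2 at the end, in percent of the L charged, ash
- amount of L2 at the end, in percent of the L charged, oak
- amount of L2 at the end, in percent of the L charged, elm
- amount of L2 at the end, in percent of the L charged, maple

The reckoning here starts with elm, with Q and D held at their charges (pseudo-first-order) and G taken at its steady level. In elm, G returns to L at 0.336 min⁻¹ and is trapped at 0.355 min⁻¹, so L leaks at a first-order constant a = 0.0119 min⁻¹, the forward constant times the trapped share of G. The pairing loss grows with the square of [L], so the two losses are equal at one concentration, the crossing concentration L*, which is a divided by twice the pairing constant: 0.0423 M. On these terms, the share of L consumed that goes to L2 is [L]/([L]+L*).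

In elm, the curve of L starts steeply, falling at 0.0290 M min⁻¹, because the charge stands 7.09 times above L*. The ratio [L]/([L]+L*) decays exponentially with constant a, and that gives each landmark. The knee of the elm curve, where L is down to half its charge, comes at 9.79 min. The elm curve crosses L* at 47.2 min. At 50 min, the ratio in elm has come down to 0.483, which gives [L] = 0.0395 M. Summing the share along the curve gives elm L2 at 66.7% of the charge, and the level it runs into, with Q and D still held at their charges, is 70.5%.

Birch, which holds the first portion of Q until 40 min, traps over that stretch at 0.248 min⁻¹, so a falls to 0.00984 min⁻¹ and L* to 0.0349 M. Birch should therefore stand above elm, because its L* is lower over that stretch. The reckoning stops there and gives no figures for ash, oak or maple.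

The forecast names birch highest, with birch 68.1%, ash 50%, oak 42%, elm 66.2% and maple 41.9%, and holds that “Oak and maple therefore effectively get just 10 min at 0 °C”. Its elm figure is lower than this reckoning's.

The flasks end with birch highest: birch 68.3%, elm 66.4%, ash 50.5%, oak 42.2%, maple 42.2%. Elm, left to 500 min, holds 70.5% as L2, beside the level of 70.5% drawn from L*. A neighbour of birch charged with 0.075 M of L starts 2.15 times above the L* of birch. There the same rule, with the first portion of Q, gives [L] = 0.0250 M at 50 min, and L2 at 38.4%. That neighbour holds 33.0% of its L and 37.7% as L2.

The constants used here are invented; what happens was integrated by code.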